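The readings stem from a simulated flask for substances that don't exist; the scatter is artificial.

At 40.0 h the north-east run held 15.3 % of other mono adduct (N) and 14.8 % of first product (M), and the north-west run held 10.7 % and 12.4 %. I took N and M as parallel additions of reagent to starting material. Dividing one rate by the other then cancels both concentrations and time, as long as neither adduct is consumed. The four readings, each with a scatter of 0.5 percentage points, gave 0.956: the selectivity factor S, N formed per M formed.

| flask | starting material | reagent | remark | time |
|---|---|---|---|---|
| north-west | 0.39 M (fed, over 2.5 d) | 0.39 M | run made earlier; the fed solution adds 0.20 times the starting volume |  |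
| north-east | 0.39 M (fed, over 2.5 d) | 0.58 M | run made earlier; the fed solution adds 0.20 times the starting volume |  |
| flask | 0.39 M (fed, over 2.5 d) | 0.780 M | the fed solution adds 0.20 times the starting volume | 2.5 d |

| run | time / h | other mono adduct / % | first product / % |
|---|---|---|---|
| north-west | 10.0 | 1.6 | 1.0 |
| north-west | 20.0 | 3.5 | 4.8 |
| north-west | 25.0 | 5.5 | 4.7 |
| north-west | 40.0 | 10.7 | 12.4 |
| north-east | 3.00 | 1.2 | 0.5 |
| north-east | 6.00 | 0.3 | 0.3 |
| north-east | 15.0 | 2.8 | 3.3 |
| north-east | 40.0 | 15.3 | 14.8 |

(readings scatter by 0.5 percentage points)

- charges are per starting volume, the dose included; the dosed solution carries all of it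
- percentages count the whole charge, also what has not yet gone in

- equivalents of reagent to starting material, everything else as given, that leave most other mono adduct at 2.5 d
- the amount of other mono adduct then, in percent of the starting material charged
- the amount of other mono adduct with the amounts as given

My own reckoning went no further than this: at 2.5 d the flask should hold S times as much N as M, provided neither adduct had by then been consumed to any extent that counts. The forecast gave 25 % of N as charged and 30 % at 3.5 equiv, on the ground that “More reagent raises conversion but also overaddition”. The flask gave 29.3 % of N as charged, and the most N, 35.7 %, came at 5.03 equiv.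

    starting material + reagent → first product (k = 0.0375 L mol⁻¹ h⁻¹)
    starting material + reagent → other mono adduct (k = 0.0377 L mol⁻¹ h⁻¹)
    reagent + first product → bis adduct (k = 5.77 × 10⁻⁴ L mol⁻¹ h⁻¹)
    reagent + other mono adduct → bis adduct (k = 0.00429 L mol⁻¹ h⁻¹)

In the flask at 2.50 d, N was being formed 1.0 times as fast as M, and the half-life of N towards bis adduct, 8.6 d, was long against the 2.5 d of the run; S times the 30.7 % of M gives 29.3 %, and the flask held 29.3 % of N beside 2.01 % of bis adduct. Read on to 4.0 d, the same recipe held 42.7 % of M, for which S gives 40.8 % of N, and it held 39.6 %.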